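**Strategy**

Locants: pyrrolidine N4–C3–C2–C1–C9a; azepine N4–C5…C8–C9–C9a; ring C = C1, C9a, C9, C10, C11, C12; lactone D = C1–O–C14–C13–C12. The plan rests on disconnecting C9=C9a and C12–C1, which unravels the azepine, ring C and lactone D to a monocyclic 3-pyrrolidinone whose single N-tether carries an enol triflate (C9), a free carbinol (C11) and an enoate (C12–C14). In one pot, palladium-catalysed enolate alkenylation joins C9 to C9a and conjugation gives the 9,9a-enamine; SmI2 then joins C1 to C12 and lactonises. The step exploits the quaternary C1 (only one enamine is possible) and the all-cis O1/O11/C13 array on ring C, which one samarium ion can template.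

Key step: step 16

Remark: 12 and the THF solution of 16 are taken as purchasable (12 is otherwise one N-acylation of the commercial oxazolidinone). The key step is a one-flask, two-stage operation; the E/Z mixture of enol triflate 18 is carried on because both isomers converge in it.

**Route**

Step 1
Reactants: 1 N-Boc-trans-4-hydroxy-D-proline methyl ester
Product: 2 O-TBS ether of 1
Conditions: TBSCl, imidazole, DMF, rt
Reagents that add atoms: tert-butyldimethylsilyl chloride, CC(C)(C)[Si](C)(C)Cl
Why: Imidazole-assisted silyl ether formation masks the future C1 oxygen through the reduction and organozinc steps; no stereocentre is touched.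

Step 2
Reactants: 2 O-TBS ether of 1
Product: 3 N-Boc-4-silyloxy-D-prolinal
Conditions: (i-Bu)2AlH, toluene, −78 °C; MeOH, then Rochelle salt
Reagents that add atoms: none
Why: Partial ester reduction should stop at the tetrahedral aluminium hemiacetal at −78 °C and release the configurationally labile aldehyde only on cold work-up (used at once).

Step 3
Reactants: 3 N-Boc-4-silyloxy-D-prolinal; 4 ethyl 2-(bromomethyl)prop-2-enoate
Product: 5 α-methylene lactone (C18 S)
Conditions: Zn, THF–sat. aq. NH4Cl, rt; lactonisation completed with PPTS, CH2Cl2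
Reagents that add atoms: none
Why: Barbier-type (Dreiding–Schmidt) allylation–lactonisation; the 2-(ethoxycarbonyl)allylzinc should add in the Felkin–Anh sense (carbamate nitrogen anti to the incoming carbon), which sets C18 as S, and the zinc alkoxide closes the α-methylene-γ-butyrolactone.

Step 4
Reactants: 5 α-methylene lactone
Product: 6 cis-α-methyl lactone (C20 S)
Conditions: H2 (1 atm), Rh/Al2O3, EtOAc, rt
Reagents that add atoms: none
Why: Heterogeneous hydrogenation should deliver H2 to the exocyclic methylene from the lactone face opposite the C18 pyrrolidinyl group, giving the cis-2,4-disubstituted lactone without migration of the double bond into the ring.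

Step 5
Reactants: 6 cis-α-methyl lactone
Product: 7 amino alcohol trifluoroacetate
Conditions: aq. CF3CO2H, 0 °C to rt; evaporation
Reagents that add atoms: trifluoroacetic acid, OC(=O)C(F)(F)F
Why: Acidolysis removes the Boc group (isobutene and CO2) and the secondary silyl ether together and leaves the amino alcohol as a storable salt.

Step 6
Reactants: 8 2,2-dimethoxyacetaldehyde; 9 methyl 2-(triphenylphosphoranylidene)propanoate
Product: 10 E-acetal enoate
Conditions: CH2Cl2, rt
Reagents that add atoms: none
Why: Wittig olefination with the stabilised α-methyl ylide should give the E-trisubstituted enoate.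

Step 7
Reactants: 10 E-acetal enoate
Product: 11 methyl (2E)-2-methyl-4-oxobut-2-enoate
Conditions: Amberlyst-15, acetone–H2O, rt
Reagents that add atoms: water, O
Why: Acid-catalysed acetal hydrolysis unmasks the enal without touching the ester or the E double bond.

Step 8
Reactants: 12 (4R)-4-benzyl-3-butanoyl-1,3-oxazolidin-2-one; 11 methyl (2E)-2-methyl-4-oxobut-2-enoate
Product: 13 syn-aldol adduct
Conditions: Bu2BOTf, i-Pr2NEt, CH2Cl2, −78 to 0 °C; then 11, −78 °C; H2O2, pH 7 buffer, MeOH
Reagents that add atoms: none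
Why: Evans syn aldol; the Z-boron enolate reacts through a Zimmerman–Traxler chair on the face away from the benzyl group and adds 1,2 to the enal, setting C10 and C11 (5R,4S-syn in 13, which is 10S,11R in the target).

Step 9
Reactants: 13 syn-aldol adduct
Product: 14 TES ether of 13
Conditions: TESCl, imidazole, DMF, 0 °C
Reagents that add atoms: chlorotriethylsilane, CC[Si](Cl)(CC)CC
Why: Silyl ether formation protects the allylic carbinol against thiolate, organozinc, amide base and the later oxidation.

Step 10
Reactants: 14 TES ether of 13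
Product: 15 S-ethyl thioester
Conditions: EtSH, n-BuLi, THF, 0 °C
Reagents that add atoms: ethanethiol, CCS
Why: Thiolate transacylation at the exocyclic imide carbonyl releases the auxiliary without epimerising C10.

Step 11
Reactants: 15 S-ethyl thioester; 16 (4-chlorobutyl)zinc bromide
Product: 17 chloro ketone
Conditions: PdCl2(PPh3)2 (cat.), THF–toluene, rt
Reagents that add atoms: none
Why: Fukuyama coupling (insertion of zerovalent palladium into the C–S bond, transmetalation, reductive elimination) should give the ketone while the enoate, the silyl ether and the alkyl chloride stay untouched.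

Step 12
Reactants: 17 chloro ketone
Product: 18 enol triflate (E/Z mixture)
Conditions: KN(SiMe3)2, PhNTf2, THF, −78 °C
Reagents that add atoms: N-phenylbis(trifluoromethanesulfonimide), O=S(=O)(N(c1ccccc1)S(=O)(=O)C(F)(F)F)C(F)(F)F
Why: Kinetic deprotonation by the bulky amide base should occur at the unhindered C8 methylene and not at the branched C10, and O-triflation of the potassium enolate gives the enol triflate.

Step 13
Reactants: 7 amino alcohol trifluoroacetate; 18 enol triflate
Product: 19 tertiary amine
Conditions: K2CO3, NaI (cat.), MeCN, 60 °C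
Reagents that add atoms: none
Why: SN2 N-alkylation of the secondary amine by the primary chloride under Finkelstein catalysis joins the two fragments; the free secondary hydroxyl is far less nucleophilic than the amine.

Step 14
Reactants: 19 tertiary amine
Product: 20 pyrrolidin-3-one
Conditions: Dess–Martin periodinane, CH2Cl2, 0 °C to rt
Reagents that add atoms: none
Why: Dess–Martin oxidation converts the only free secondary alcohol into the C1 ketone; C3 is β to the new carbonyl and cannot epimerise.

Step 15
Reactants: 20 pyrrolidin-3-one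
Product: 21 hydroxy keto enol triflate
Conditions: HF·pyridine, THF–pyridine, 0 °C
Reagents that add atoms: none
Why: Fluoride cleaves the triethylsilyl ether and frees the C11 hydroxyl needed to bind samarium, under conditions that leave the enol triflate and both esters intact.

Step 16
Reactants: 21 hydroxy keto enol triflate
Product: 24 target CNP0154902.3, via non-conjugated bicyclic aminoketone 22 (not isolated), via conjugated aminoenone 23 (not isolated)
Conditions: Pd2(dba)3 (cat.), XPhos, K3PO4, THF, 60 °C; then same flask, −78 °C: SmI2, HMPA, t-BuOH, THF; AcOH quench at −78 °C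
Reagents that add atoms: none
Why: Zerovalent palladium inserts into the enol triflate and the potassium enolate of the amino ketone is alkenylated at C9a (intramolecular ketone α-alkenylation), which closes the azepine as a seven-membered ring by C–C reductive elimination, and phosphate then shifts the C8=C9 bond into conjugation, so both triflate isomers and both C9a epimers converge on aminoenone 23 with C9=C9a. SmI2 reduces the enone carbonyl to its ketyl radical anion, which closes ring C by 6-exo-trig attack of C1 on C12 of the enoate (ketyl–olefin cyclisation), and the samarium alkoxide on O1 closes lactone D by 5-exo-trig acyl substitution on the methyl ester. C1 and C12 are set by one trivalent samarium ion that bridges the ketyl oxygen and the free C11 hydroxyl in a chair-like transition state (O1 and O11 cis-diaxial, enoate arm equatorial, C10 ethyl pseudo-axial away from C8), which also keeps the bulky O–Sm group anti to the C3 lactone, and C13 is set by protonation of the samarium enolate on the face away from the quaternary C1. The closest known reaction types are the palladium-catalysed coupling of amino-tethered vinyl halides with ketone enolates and hydroxyl-directed SmI2 ketyl–olefin lactonisations. The step needs alkenylation at C9a and not at C2 (seven- against eight-membered ring), bond formation at the carbonyl carbon and not at C9 of the enone radical anion (C9 could only close a four-membered ring), and lactonisation on O1 and not on O11 (alkoxide against neutral hydroxyl, cold acidic quench).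

**Compound list**

1 | 1-tert-butyl 2-methyl (2R,4S)-4-hydroxypyrrolidine-1,2-dicarboxylate | CC(C)(C)OC(=O)N1C[C@@H](O)C[C@@H]1C(=O)OC | starting material
2 | 1-tert-butyl 2-methyl (2R,4S)-4-[(tert-butyldimethylsilyl)oxy]pyrrolidine-1,2-dicarboxylate | CC(C)(C)OC(=O)N1C[C@@H](O[Si](C)(C)C(C)(C)C)C[C@@H]1C(=O)OC | intermediate
3 | tert-butyl (2R,4S)-4-[(tert-butyldimethylsilyl)oxy]-2-formylpyrrolidine-1-carboxylate | CC(C)(C)OC(=O)N1C[C@@H](O[Si](C)(C)C(C)(C)C)C[C@@H]1C=O | intermediate
4 | ethyl 2-(bromomethyl)prop-2-enoate | CCOC(=O)C(=C)CBr | starting material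
5 | tert-butyl (2R,4S)-4-[(tert-butyldimethylsilyl)oxy]-2-[(2S)-4-methylidene-5-oxooxolan-2-yl]pyrrolidine-1-carboxylate | CC(C)(C)OC(=O)N1C[C@@H](O[Si](C)(C)C(C)(C)C)C[C@@H]1[C@@H]1CC(=C)C(=O)O1 | intermediate
6 | tert-butyl (2R,4S)-4-[(tert-butyldimethylsilyl)oxy]-2-[(2S,4S)-4-methyl-5-oxooxolan-2-yl]pyrrolidine-1-carboxylate | CC(C)(C)OC(=O)N1C[C@@H](O[Si](C)(C)C(C)(C)C)C[C@@H]1[C@@H]1C[C@H](C)C(=O)O1 | intermediate
7 | (3S,5S)-5-[(2R,4S)-4-hydroxypyrrolidin-2-yl]-3-methyloxolan-2-one trifluoroacetate | N1C[C@@H](O)C[C@@H]1[C@@H]1C[C@H](C)C(=O)O1.OC(=O)C(F)(F)F | intermediate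
8 | 2,2-dimethoxyacetaldehyde | COC(OC)C=O | starting material
9 | methyl 2-(triphenylphosphoranylidene)propanoate | COC(=O)C(C)=P(c1ccccc1)(c1ccccc1)c1ccccc1 | starting material
10 | methyl (2E)-4,4-dimethoxy-2-methylbut-2-enoate | COC(OC)/C=C(\C)C(=O)OC | intermediate
11 | methyl (2E)-2-methyl-4-oxobut-2-enoate | O=C/C=C(\C)C(=O)OC | intermediate
12 | (4R)-4-benzyl-3-butanoyl-1,3-oxazolidin-2-one | CCCC(=O)N1[C@H](Cc2ccccc2)COC1=O | starting material
13 | methyl (2E,4S,5R)-5-{[(4R)-4-benzyl-2-oxo-1,3-oxazolidin-3-yl]carbonyl}-4-hydroxy-2-methylhept-2-enoate | CC[C@@H](C(=O)N1[C@H](Cc2ccccc2)COC1=O)[C@@H](O)/C=C(\C)C(=O)OC | intermediate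
14 | methyl (2E,4S,5R)-5-{[(4R)-4-benzyl-2-oxo-1,3-oxazolidin-3-yl]carbonyl}-2-methyl-4-[(triethylsilyl)oxy]hept-2-enoate | CC[C@@H](C(=O)N1[C@H](Cc2ccccc2)COC1=O)[C@@H](O[Si](CC)(CC)CC)/C=C(\C)C(=O)OC | intermediate
15 | methyl (2E,4S,5R)-5-[(ethylsulfanyl)carbonyl]-2-methyl-4-[(triethylsilyl)oxy]hept-2-enoate | CC[C@@H](C(=O)SCC)[C@@H](O[Si](CC)(CC)CC)/C=C(\C)C(=O)OC | intermediate
16 | (4-chlorobutyl)zinc bromide (THF solution) | ClCCCC[Zn]Br | starting material
17 | methyl (2E,4S,5R)-10-chloro-5-ethyl-2-methyl-6-oxo-4-[(triethylsilyl)oxy]dec-2-enoate | CC[C@@H](C(=O)CCCCCl)[C@@H](O[Si](CC)(CC)CC)/C=C(\C)C(=O)OC | intermediate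
18 | methyl (2E,4S,5R)-10-chloro-5-ethyl-2-methyl-4-[(triethylsilyl)oxy]-6-{[(trifluoromethyl)sulfonyl]oxy}deca-2,6-dienoate (6E/6Z mixture) | CC[C@@H](C(OS(=O)(=O)C(F)(F)F)=CCCCCl)[C@@H](O[Si](CC)(CC)CC)/C=C(\C)C(=O)OC | intermediate
19 | methyl (2E,4S,5R)-5-ethyl-10-{(2R,4S)-4-hydroxy-2-[(2S,4S)-4-methyl-5-oxooxolan-2-yl]pyrrolidin-1-yl}-2-methyl-4-[(triethylsilyl)oxy]-6-{[(trifluoromethyl)sulfonyl]oxy}deca-2,6-dienoate (6E/6Z) | CC[C@@H](C(OS(=O)(=O)C(F)(F)F)=CCCCN1C[C@@H](O)C[C@@H]1[C@@H]1C[C@H](C)C(=O)O1)[C@@H](O[Si](CC)(CC)CC)/C=C(\C)C(=O)OC | intermediate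
20 | methyl (2E,4S,5R)-5-ethyl-2-methyl-10-{(2R)-2-[(2S,4S)-4-methyl-5-oxooxolan-2-yl]-4-oxopyrrolidin-1-yl}-4-[(triethylsilyl)oxy]-6-{[(trifluoromethyl)sulfonyl]oxy}deca-2,6-dienoate (6E/6Z) | CC[C@@H](C(OS(=O)(=O)C(F)(F)F)=CCCCN1CC(=O)C[C@@H]1[C@@H]1C[C@H](C)C(=O)O1)[C@@H](O[Si](CC)(CC)CC)/C=C(\C)C(=O)OC | intermediate
21 | methyl (2E,4S,5R)-5-ethyl-4-hydroxy-2-methyl-10-{(2R)-2-[(2S,4S)-4-methyl-5-oxooxolan-2-yl]-4-oxopyrrolidin-1-yl}-6-{[(trifluoromethyl)sulfonyl]oxy}deca-2,6-dienoate (6E/6Z) | CC[C@@H](C(OS(=O)(=O)C(F)(F)F)=CCCCN1CC(=O)C[C@@H]1[C@@H]1C[C@H](C)C(=O)O1)[C@@H](O)/C=C(\C)C(=O)OC | intermediate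
22 | methyl (2E,4S,5S)-4-hydroxy-2-methyl-5-{(3R)-3-[(2S,4S)-4-methyl-5-oxooxolan-2-yl]-1-oxo-2,3,5,6,7,9a-hexahydro-1H-pyrrolo[1,2-a]azepin-9-yl}hept-2-enoate (C9a epimers; not isolated) | O=C1C[C@H]([C@@H]3C[C@H](C)C(=O)O3)N2CCCC=C(C12)[C@H](CC)[C@@H](O)/C=C(\C)C(=O)OC | intermediate
23 | methyl (2E,4S,5S)-4-hydroxy-2-methyl-5-{(3R)-3-[(2S,4S)-4-methyl-5-oxooxolan-2-yl]-1-oxo-2,3,5,6,7,8-hexahydro-1H-pyrrolo[1,2-a]azepin-9-yl}hept-2-enoate (not isolated) | O=C1C[C@H]([C@@H]3C[C@H](C)C(=O)O3)N2CCCCC(=C12)[C@H](CC)[C@@H](O)/C=C(\C)C(=O)OC | intermediate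
24 | CNP0154902.3: pentacyclic 9,9a-enamine; ring C carries 10-ethyl (10S) and 11-hydroxy (11R) and is fused at C1–C12 to the α-methyl-γ-lactone D with its oxygen on C1 (1R,12R,13R); C3 (3R) carries the (2S,4S)-4-methyl-5-oxooxolan-2-yl group | CC[C@H]1C2=C3N(CCCC2)[C@@H]([C@@H]2C[C@H](C)C(=O)O2)C[C@]32OC(=O)[C@H](C)[C@@H]2[C@@H]1O | target

**Totals and risks**

Total step count: 16. Longest linear sequence: 11 steps (steps 6 to 12, then 13 to 16).

Steps most likely to fail:

1. Step 16. The seven-membered C9–C9a closure may be slow, and the enone radical anion may be protonated at C9 (conjugate reduction) or lose the α-amino group before it cyclises. Fallback (sets out from 21, returns at 24): only the palladium stage is run, at room temperature and stopped before the base has moved the double bond, so that the non-conjugated ketone 22 is isolated. Its ordinary, non-conjugated ketyl is then cyclised and lactonised with SmI2, HMPA and t-BuOH under the same hydroxyl direction to the 8,9-unsaturated 9a-H pentacycle F1. The C8=C9 bond is finally moved to C9=C9a by rhodium-catalysed allylamine-to-enamine isomerisation ([Rh(cod)2]BF4, BINAP, THF, 60 °C), so the enamine is made last instead of before the radical step.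

2. Step 12. Enolisation may stray toward C10, with epimerisation there or β-elimination of the silyloxy group. Fallback (sets out from 15, returns at 18): thioester 15 is coupled under Liebeskind–Srogl conditions (Pd2(dba)3, tri(2-furyl)phosphine, copper thiophene-2-carboxylate CuO2CC4H3S, THF) with (E)-(4-chlorobut-1-en-1-yl)boronic acid to the enone F5. Conjugate hydride addition with LiBH(s-Bu)3 at −78 °C then generates the C8–C9 enolate regiospecifically, without any deprotonation, and PhNTf2 traps it as 18.

3. Step 3. Facial selectivity of the allylzinc addition at C18 may be poor. Fallback (sets out from 3, returns at 6): reagent-controlled allylation with the B-allyldiisopinocampheylborane enantiomer that reinforces the Felkin sense gives the homoallylic alcohol F2. Acylation with methacryloyl chloride (Et3N, DMAP) gives the methacrylate F3, and ring-closing metathesis with the second-generation Grubbs catalyst gives the butenolide F4. Hydrogenation over Rh/Al2O3 from the face away from the pyrrolidine returns to 6.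

Further compounds
F1 | step 16 | 8,9-didehydro-9a-hydro isomer of 24 (C8=C9 allylic amine, C9a epimers, all other stereocentres as in 24) | CC[C@H]1C2=CCCCN3[C@@H]([C@@H]4C[C@H](C)C(=O)O4)C[C@]4(OC(=O)[C@H](C)[C@@H]4[C@@H]1O)C23
F2 | step 3 | tert-butyl (2R,4S)-4-[(tert-butyldimethylsilyl)oxy]-2-[(1S)-1-hydroxybut-3-en-1-yl]pyrrolidine-1-carboxylate | CC(C)(C)OC(=O)N1C[C@@H](O[Si](C)(C)C(C)(C)C)C[C@@H]1[C@@H](O)CC=C
F3 | step 3 | (1S)-1-{(2R,4S)-1-(tert-butoxycarbonyl)-4-[(tert-butyldimethylsilyl)oxy]pyrrolidin-2-yl}but-3-en-1-yl 2-methylprop-2-enoate | CC(C)(C)OC(=O)N1C[C@@H](O[Si](C)(C)C(C)(C)C)C[C@@H]1[C@@H](OC(=O)C(C)=C)CC=C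
F4 | step 3 | tert-butyl (2R,4S)-4-[(tert-butyldimethylsilyl)oxy]-2-[(2S)-4-methyl-5-oxo-2,5-dihydrofuran-2-yl]pyrrolidine-1-carboxylate | CC(C)(C)OC(=O)N1C[C@@H](O[Si](C)(C)C(C)(C)C)C[C@@H]1[C@@H]1C=C(C)C(=O)O1
F5 | step 12 | methyl (2E,4S,5R,7E)-10-chloro-5-ethyl-2-methyl-6-oxo-4-[(triethylsilyl)oxy]deca-2,7-dienoate | CC[C@@H](C(=O)/C=C/CCCl)[C@@H](O[Si](CC)(CC)CC)/C=C(\C)C(=O)OC
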